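The ten-membered ring is closed late at C3–C4 (germacrane numbering), where the ring methylene C3 meets the fully substituted alkene carbon C4 that also carries C15. C4 is therefore introduced as a gem-dibromoalkene on an all-trans γ-lactone whose C8 side chain ends in a C3 alkylzinc: an intramolecular, trans-selective Negishi coupling joins C3 to C4 at the bromine trans to the lactone carbon C6, fixing the ring alkene geometry, and leaves the cis bromine as the handle for the hydroxymethyl carbon C15. The lactone core (C6, C7, C11) comes from a dithiane conjugate addition–methylation on a chiral butenolide; C8 is set by oxazaborolidine reduction.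

Key step: step 16

Remark: germacrane numbering is used throughout (ring carbons C1–C10, lactone carbons C11–C13 with the lactone oxygen on C6, C14 = methyl on C10, C15 = CH2OH carbon on C4, ester oxygen on C8); compounds 1, 2, 6, 9, 10 and 13 are assumed to be commercially available.

Step 1
Reactants: 1 3-[(tert-butyldimethylsilyl)oxy]propanal; 2 methyl 2-[bis(2,2,2-trifluoroethoxy)phosphoryl]propanoate
Product: 3 methyl (2Z)-5-[(tert-butyldimethylsilyl)oxy]-2-methylpent-2-enoate
Conditions: KN(SiMe3)2, 18-crown-6, THF, −78 °C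
Reagents that add atoms: none
Why: Still–Gennari olefination; the electron-poor phosphonate with a dissociated potassium counter-ion should collapse kinetically to the (Z)-trisubstituted enoate, which sets the (Z)-C1=C10 alkene (ester carbon = C9).

Step 2
Reactants: 3 methyl (2Z)-5-[(tert-butyldimethylsilyl)oxy]-2-methylpent-2-enoate
Product: 4 (2Z)-5-[(tert-butyldimethylsilyl)oxy]-2-methylpent-2-en-1-ol
Conditions: i-Bu2AlH (2.2 equiv), CH2Cl2, −78 °C
Reagents that add atoms: none
Why: 1,2-reduction of the enoate by the aluminium hydride should give the allylic alcohol without touching the alkene geometry or the silyl ether.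

Step 3
Reactants: 4 (2Z)-5-[(tert-butyldimethylsilyl)oxy]-2-methylpent-2-en-1-ol
Product: 5 {[(3Z)-5-bromo-4-methylpent-3-en-1-yl]oxy}(tert-butyl)dimethylsilane
Conditions: CBr4, PPh3, CH2Cl2, 0 °C
Reagents that add atoms: carbon tetrabromide, BrC(Br)(Br)Br
Why: Appel bromination; SN2 displacement at the primary allylic carbon under neutral conditions should keep the (Z)-alkene intact.

Step 4
Reactants: 5 {[(3Z)-5-bromo-4-methylpent-3-en-1-yl]oxy}(tert-butyl)dimethylsilane; 6 1,3-dithiane
Product: 8 tert-butyl{[(3Z)-5-(1,3-dithian-2-yl)-4-methylpent-3-en-1-yl]oxy}dimethylsilane, via 2-lithio-1,3-dithiane 7 (not isolated)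
Conditions: 6, n-BuLi, THF, −30 °C; then 5, −78 to −20 °C
Reagents that add atoms: none
Why: Corey–Seebach alkylation; the soft dithiane anion should attack the primary allylic bromide by SN2 and make C8 an acyl-anion equivalent joined to C9.

Step 5
Reactants: 9 [(tert-butyldimethylsilyl)oxy]acetaldehyde; 10 ethyl 2-(triphenyl-λ5-phosphanylidene)propanoate
Product: 11 ethyl (2E)-4-[(tert-butyldimethylsilyl)oxy]-2-methylbut-2-enoate
Conditions: CH2Cl2, 25 °C
Reagents that add atoms: none
Why: Wittig reaction of a stabilised ylide, expected to give the (E)-trisubstituted enoate of the ester side chain.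

Step 6
Reactants: 11 ethyl (2E)-4-[(tert-butyldimethylsilyl)oxy]-2-methylbut-2-enoate
Product: 12 (2E)-4-[(tert-butyldimethylsilyl)oxy]-2-methylbut-2-enoic acid
Conditions: LiOH·H2O, THF/MeOH/H2O, 0 to 25 °C; then 1 M HCl to pH 4, 0 °C
Reagents that add atoms: lithium hydroxide, [Li+].[OH-]
Why: Saponification of the ethyl ester; the primary allylic silyl ether should survive aqueous hydroxide and a brief cold acidification.

Step 7
Reactants: 13 (5S)-5-(hydroxymethyl)furan-2(5H)-one
Product: 14 (5S)-5-{[(triethylsilyl)oxy]methyl}furan-2(5H)-one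
Conditions: Et3SiCl, imidazole, CH2Cl2, 0 °C
Reagents that add atoms: chlorotriethylsilane, CC[Si](Cl)(CC)CC
Why: Silylation of the primary alcohol; the triethylsilyl ether is chosen because it can later be oxidised directly in the presence of the tert-butyldimethylsilyl ether, and C6 is taken from the chiral pool.

Step 8
Reactants: 8 tert-butyl{[(3Z)-5-(1,3-dithian-2-yl)-4-methylpent-3-en-1-yl]oxy}dimethylsilane; 14 (5S)-5-{[(triethylsilyl)oxy]methyl}furan-2(5H)-one
Product: 17 (3S,4S,5S)-4-{2-[(2Z)-5-[(tert-butyldimethylsilyl)oxy]-2-methylpent-2-en-1-yl]-1,3-dithian-2-yl}-3-methyl-5-{[(triethylsilyl)oxy]methyl}oxolan-2-one, via lithiated dithiane 15 (not isolated), via lithium lactone enolate 16 (not isolated)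
Conditions: 8, n-BuLi, THF, −30 °C; HMPA, then 14, −78 °C; then MeI, −78 to −40 °C
Reagents that add atoms: iodomethane, CI
Why: Tandem conjugate addition–enolate alkylation; the HMPA-separated dithiane anion should add 1,4 to the butenolide anti to the C6 silyloxymethyl group (sets C7), and the enolate should be methylated anti to the bulky dithianyl group (sets C11), giving the all-trans lactone.

Step 9
Reactants: 17 (3S,4S,5S)-4-{2-[(2Z)-5-[(tert-butyldimethylsilyl)oxy]-2-methylpent-2-en-1-yl]-1,3-dithian-2-yl}-3-methyl-5-{[(triethylsilyl)oxy]methyl}oxolan-2-one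
Product: 18 (2S,3S,4S)-3-{2-[(2Z)-5-[(tert-butyldimethylsilyl)oxy]-2-methylpent-2-en-1-yl]-1,3-dithian-2-yl}-4-methyl-5-oxooxolane-2-carbaldehyde
Conditions: (COCl)2, DMSO, CH2Cl2, −78 to −40 °C; then Et3N, −78 to 0 °C
Reagents that add atoms: none
Why: Swern oxidation applied directly to a primary triethylsilyl ether; chlorodimethylsulfonium chloride should cleave and oxidise it to the C5 aldehyde while the tert-butyldimethylsilyl ether and the dithiane stay intact, and the aldehyde is used crude to protect C6.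

Step 10
Reactants: 18 (2S,3S,4S)-3-{2-[(2Z)-5-[(tert-butyldimethylsilyl)oxy]-2-methylpent-2-en-1-yl]-1,3-dithian-2-yl}-4-methyl-5-oxooxolane-2-carbaldehyde
Product: 19 (3S,4S,5S)-4-{2-[(2Z)-5-[(tert-butyldimethylsilyl)oxy]-2-methylpent-2-en-1-yl]-1,3-dithian-2-yl}-5-(2,2-dibromoethenyl)-3-methyloxolan-2-one
Conditions: CBr4, PPh3, 2,6-lutidine, CH2Cl2, 0 °C
Reagents that add atoms: carbon tetrabromide, BrC(Br)(Br)Br
Why: Ramirez dibromo-olefination (first stage of the Corey–Fuchs sequence); the ylide should convert the aldehyde into the C5=C4 gem-dibromoalkene under buffered, non-epimerising conditions.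

Step 11
Reactants: 19 (3S,4S,5S)-4-{2-[(2Z)-5-[(tert-butyldimethylsilyl)oxy]-2-methylpent-2-en-1-yl]-1,3-dithian-2-yl}-5-(2,2-dibromoethenyl)-3-methyloxolan-2-one
Product: 20 (3S,4S,5S)-5-(2,2-dibromoethenyl)-4-{2-[(2Z)-5-hydroxy-2-methylpent-2-en-1-yl]-1,3-dithian-2-yl}-3-methyloxolan-2-one
Conditions: HF·pyridine, pyridine, THF, 0 to 25 °C
Reagents that add atoms: none
Why: Fluoride-mediated desilylation of the primary silyl ether at C3; the lactone, dithiane and dibromoalkene are stable to buffered HF.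

Step 12
Reactants: 20 (3S,4S,5S)-5-(2,2-dibromoethenyl)-4-{2-[(2Z)-5-hydroxy-2-methylpent-2-en-1-yl]-1,3-dithian-2-yl}-3-methyloxolan-2-one
Product: 21 (3S,4S,5S)-5-(2,2-dibromoethenyl)-4-{2-[(2Z)-5-iodo-2-methylpent-2-en-1-yl]-1,3-dithian-2-yl}-3-methyloxolan-2-one
Conditions: I2, PPh3, imidazole, CH2Cl2, 0 °C
Reagents that add atoms: iodine, II
Why: Appel-type iodination; the preformed iodophosphonium species should convert the primary alcohol into the C3 iodide by SN2 without attacking the dithiane.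

Step 13
Reactants: 21 (3S,4S,5S)-5-(2,2-dibromoethenyl)-4-{2-[(2Z)-5-iodo-2-methylpent-2-en-1-yl]-1,3-dithian-2-yl}-3-methyloxolan-2-one
Product: 22 (3S,4S,5S)-5-(2,2-dibromoethenyl)-4-[(3Z)-6-iodo-3-methylhex-3-enoyl]-3-methyloxolan-2-one
Conditions: MeI, CaCO3, MeCN/H2O (9:1), 40 °C
Reagents that add atoms: water, O
Why: Thioacetal hydrolysis by S-methylation; the near-neutral carbonate buffer should unmask the C8 ketone without moving the β,γ-alkene into conjugation or opening the lactone, and the ketone is reduced at once.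

Step 14
Reactants: 22 (3S,4S,5S)-5-(2,2-dibromoethenyl)-4-[(3Z)-6-iodo-3-methylhex-3-enoyl]-3-methyloxolan-2-one
Product: 23 (3S,4R,5S)-5-(2,2-dibromoethenyl)-4-[(1S,3Z)-1-hydroxy-6-iodo-3-methylhex-3-en-1-yl]-3-methyloxolan-2-one
Conditions: (R)-2-methyl-CBS-oxazaborolidine, catecholborane, toluene/CH2Cl2, −78 °C; MeOH quench
Reagents that add atoms: none
Why: Corey–Bakshi–Shibata reduction; with the branched ring carbon C7 as the large and the C9 methylene as the small substituent, the (R)-oxazaborolidine should deliver hydride to the face that gives the (8S)-carbinol, and catecholborane at −78 °C spares the lactone and the halides.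

Step 15
Reactants: 23 (3S,4R,5S)-5-(2,2-dibromoethenyl)-4-[(1S,3Z)-1-hydroxy-6-iodo-3-methylhex-3-en-1-yl]-3-methyloxolan-2-one; 12 (2E)-4-[(tert-butyldimethylsilyl)oxy]-2-methylbut-2-enoic acid
Product: 25 (1S,3Z)-1-[(2S,3R,4S)-2-(2,2-dibromoethenyl)-4-methyl-5-oxooxolan-3-yl]-6-iodo-3-methylhex-3-en-1-yl (2E)-4-[(tert-butyldimethylsilyl)oxy]-2-methylbut-2-enoate, via mixed anhydride 24 (not isolated)
Conditions: 12, 2,4,6-trichlorobenzoyl chloride, Et3N, THF, 25 °C; then 23, DMAP, toluene, 25 °C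
Reagents that add atoms: none
Why: Yamaguchi esterification; acyl transfer from the mixed anhydride to the hindered C8 hydroxyl should proceed with retention at C8 and without isomerising the (E)-enoate.

Step 16
Reactants: 25 (1S,3Z)-1-[(2S,3R,4S)-2-(2,2-dibromoethenyl)-4-methyl-5-oxooxolan-3-yl]-6-iodo-3-methylhex-3-en-1-yl (2E)-4-[(tert-butyldimethylsilyl)oxy]-2-methylbut-2-enoate
Product: 27 (3S,3aR,4S,6Z,10Z,11aS)-10-bromo-3,6-dimethyl-2-oxo-2,3,3a,4,5,8,9,11a-octahydrocyclodeca[b]furan-4-yl (2E)-4-[(tert-butyldimethylsilyl)oxy]-2-methylbut-2-enoate, via alkylzinc iodide 26 (not isolated)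
Conditions: Zn dust (activated with BrCH2CH2Br and Me3SiCl), LiCl, THF, 30 °C; then syringe-pump addition to PdCl2(DPEphos) (10 mol %), THF/DMF, 40 °C, final 0.002 M
Reagents that add atoms: none
Why: Zinc inserts into the primary C3–I bond (the dibromoalkene, lactone and enoate are inert to zinc dust at 30 °C) to give the homoallylic alkylzinc iodide 26; zerovalent palladium then adds to the C4–Br bond that is trans to the lactone carbon C6, the tethered alkylzinc transmetalates and reductive elimination forms C3–C4. The closest known reaction type is the trans-selective palladium-catalysed monoalkylation of 1,1-dibromo-1-alkenes by alkylzinc halides (Negishi coupling), run here within one molecule under slow-addition pseudo-high dilution. The ten-membered carbocycle closes through an eleven-membered palladacycle in an endo mode, both alkene carbons C4 and C5 ending inside the new ring. No stereocentre is created; the C4=C5 geometry (C3 trans to C6, the remaining bromine cis to C6) follows from the site of oxidative addition and from retention at the alkenyl–palladium bond. The step needs site selectivity between the two bromines and ring closure in preference to oligomerisation and β-hydride elimination: the cis bromine is shielded by the lactone ring on C6 and the monobromoalkene formed is far less reactive than the dibromide, the wide-bite-angle DPEphos ligand speeds reductive elimination over β-hydride loss, and the trans-lactone together with the (Z)-C1=C10 alkene turns the C8 chain back toward C4 while dilution keeps two molecules apart.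

Step 17
Reactants: 27 (3S,3aR,4S,6Z,10Z,11aS)-10-bromo-3,6-dimethyl-2-oxo-2,3,3a,4,5,8,9,11a-octahydrocyclodeca[b]furan-4-yl (2E)-4-[(tert-butyldimethylsilyl)oxy]-2-methylbut-2-enoate
Product: 28 (3S,3aR,4S,6Z,10Z,11aR)-10-(hydroxymethyl)-3,6-dimethyl-2-oxo-2,3,3a,4,5,8,9,11a-octahydrocyclodeca[b]furan-4-yl (2E)-4-[(tert-butyldimethylsilyl)oxy]-2-methylbut-2-enoate
Conditions: Bu3SnCH2OH, Pd(PPh3)4, 1,4-dioxane, 80 °C
Reagents that add atoms: (tributylstannyl)methanol, CCCC[Sn](CCCC)(CCCC)CO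
Why: Stille coupling; oxidative addition at the remaining alkenyl bromide and transfer of the hydroxymethyl group from tin should install C15 with retention of the C4=C5 geometry.

Step 18
Reactants: 28 (3S,3aR,4S,6Z,10Z,11aR)-10-(hydroxymethyl)-3,6-dimethyl-2-oxo-2,3,3a,4,5,8,9,11a-octahydrocyclodeca[b]furan-4-yl (2E)-4-[(tert-butyldimethylsilyl)oxy]-2-methylbut-2-enoate
Product: 29 (3S,3aR,4S,6Z,10Z,11aR)-10-(hydroxymethyl)-3,6-dimethyl-2-oxo-2,3,3a,4,5,8,9,11a-octahydrocyclodeca[b]furan-4-yl (2E)-4-hydroxy-2-methylbut-2-enoate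
Conditions: HF·pyridine, pyridine, THF, 0 °C
Reagents that add atoms: none
Why: Buffered fluoride desilylation of the primary allylic silyl ether should free the side-chain alcohol without acyl migration or lactone opening.

Compound list
1 | 3-[(tert-butyldimethylsilyl)oxy]propanal | O=CCCO[Si](C)(C)C(C)(C)C | starting material
2 | methyl 2-[bis(2,2,2-trifluoroethoxy)phosphoryl]propanoate | COC(=O)C(C)P(=O)(OCC(F)(F)F)OCC(F)(F)F | starting material
3 | methyl (2Z)-5-[(tert-butyldimethylsilyl)oxy]-2-methylpent-2-enoate | COC(=O)/C(C)=C\CCO[Si](C)(C)C(C)(C)C | intermediate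
4 | (2Z)-5-[(tert-butyldimethylsilyl)oxy]-2-methylpent-2-en-1-ol | OC/C(C)=C\CCO[Si](C)(C)C(C)(C)C | intermediate
5 | {[(3Z)-5-bromo-4-methylpent-3-en-1-yl]oxy}(tert-butyl)dimethylsilane | BrC/C(C)=C\CCO[Si](C)(C)C(C)(C)C | intermediate
6 | 1,3-dithiane | C1CSCSC1 | starting material
7 | 2-lithio-1,3-dithiane | [Li]C1SCCCS1 | intermediate
8 | tert-butyl{[(3Z)-5-(1,3-dithian-2-yl)-4-methylpent-3-en-1-yl]oxy}dimethylsilane | CC(C)(C)[Si](C)(C)OCC/C=C(C)\CC1SCCCS1 | intermediate
9 | [(tert-butyldimethylsilyl)oxy]acetaldehyde | O=CCO[Si](C)(C)C(C)(C)C | starting material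
10 | ethyl 2-(triphenyl-λ5-phosphanylidene)propanoate | CCOC(=O)C(C)=P(c1ccccc1)(c1ccccc1)c1ccccc1 | starting material
11 | ethyl (2E)-4-[(tert-butyldimethylsilyl)oxy]-2-methylbut-2-enoate | CCOC(=O)/C(C)=C/CO[Si](C)(C)C(C)(C)C | intermediate
12 | (2E)-4-[(tert-butyldimethylsilyl)oxy]-2-methylbut-2-enoic acid | OC(=O)/C(C)=C/CO[Si](C)(C)C(C)(C)C | intermediate
13 | (5S)-5-(hydroxymethyl)furan-2(5H)-one | OC[C@H]1OC(=O)C=C1 | starting material
14 | (5S)-5-{[(triethylsilyl)oxy]methyl}furan-2(5H)-one | CC[Si](CC)(CC)OC[C@H]1OC(=O)C=C1 | intermediate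
15 | 2-lithio derivative of dithiane 8 (lithium on the dithiane carbon, the future C8) | [Li]C1(C/C(C)=C\CCO[Si](C)(C)C(C)(C)C)SCCCS1 | intermediate
16 | lithium enolate of the (4S,5S)-4-dithianyl-5-(triethylsilyloxymethyl) lactone (C7 set, C11 sp2) | CC[Si](CC)(CC)OC[C@H]1OC(O[Li])=C[C@@H]1C2(C/C(C)=C\CCO[Si](C)(C)C(C)(C)C)SCCCS2 | intermediate
17 | (3S,4S,5S)-4-{2-[(2Z)-5-[(tert-butyldimethylsilyl)oxy]-2-methylpent-2-en-1-yl]-1,3-dithian-2-yl}-3-methyl-5-{[(triethylsilyl)oxy]methyl}oxolan-2-one (all-trans lactone) | CC[Si](CC)(CC)OC[C@H]1OC(=O)[C@@H](C)[C@@H]1C2(C/C(C)=C\CCO[Si](C)(C)C(C)(C)C)SCCCS2 | intermediate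
18 | (2S,3S,4S)-3-{2-[(2Z)-5-[(tert-butyldimethylsilyl)oxy]-2-methylpent-2-en-1-yl]-1,3-dithian-2-yl}-4-methyl-5-oxooxolane-2-carbaldehyde | O=C[C@H]1OC(=O)[C@@H](C)[C@@H]1C2(C/C(C)=C\CCO[Si](C)(C)C(C)(C)C)SCCCS2 | intermediate
19 | (3S,4S,5S)-4-{2-[(2Z)-5-[(tert-butyldimethylsilyl)oxy]-2-methylpent-2-en-1-yl]-1,3-dithian-2-yl}-5-(2,2-dibromoethenyl)-3-methyloxolan-2-one | BrC(Br)=C[C@H]1OC(=O)[C@@H](C)[C@@H]1C2(C/C(C)=C\CCO[Si](C)(C)C(C)(C)C)SCCCS2 | intermediate
20 | (3S,4S,5S)-5-(2,2-dibromoethenyl)-4-{2-[(2Z)-5-hydroxy-2-methylpent-2-en-1-yl]-1,3-dithian-2-yl}-3-methyloxolan-2-one | BrC(Br)=C[C@H]1OC(=O)[C@@H](C)[C@@H]1C2(C/C(C)=C\CCO)SCCCS2 | intermediate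
21 | (3S,4S,5S)-5-(2,2-dibromoethenyl)-4-{2-[(2Z)-5-iodo-2-methylpent-2-en-1-yl]-1,3-dithian-2-yl}-3-methyloxolan-2-one | BrC(Br)=C[C@H]1OC(=O)[C@@H](C)[C@@H]1C2(C/C(C)=C\CCI)SCCCS2 | intermediate
22 | (3S,4S,5S)-5-(2,2-dibromoethenyl)-4-[(3Z)-6-iodo-3-methylhex-3-enoyl]-3-methyloxolan-2-one | BrC(Br)=C[C@H]1OC(=O)[C@@H](C)[C@@H]1C(=O)C/C(C)=C\CCI | intermediate
23 | (3S,4R,5S)-5-(2,2-dibromoethenyl)-4-[(1S,3Z)-1-hydroxy-6-iodo-3-methylhex-3-en-1-yl]-3-methyloxolan-2-one | BrC(Br)=C[C@H]1OC(=O)[C@@H](C)[C@@H]1[C@@H](O)C/C(C)=C\CCI | intermediate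
24 | (2E)-4-[(tert-butyldimethylsilyl)oxy]-2-methylbut-2-enoic 2,4,6-trichlorobenzoic anhydride | CC(C)(C)[Si](C)(C)OC/C=C(\C)C(=O)OC(=O)c1c(Cl)cc(Cl)cc1Cl | intermediate
25 | (1S,3Z)-1-[(2S,3R,4S)-2-(2,2-dibromoethenyl)-4-methyl-5-oxooxolan-3-yl]-6-iodo-3-methylhex-3-en-1-yl (2E)-4-[(tert-butyldimethylsilyl)oxy]-2-methylbut-2-enoate | BrC(Br)=C[C@H]1OC(=O)[C@@H](C)[C@@H]1[C@@H](OC(=O)/C(C)=C/CO[Si](C)(C)C(C)(C)C)C/C(C)=C\CCI | intermediate
26 | alkylzinc iodide of 25 (C3–ZnI in place of C3–I) | BrC(Br)=C[C@H]1OC(=O)[C@@H](C)[C@@H]1[C@@H](OC(=O)/C(C)=C/CO[Si](C)(C)C(C)(C)C)C/C(C)=C\CC[Zn]I | intermediate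
27 | (3S,3aR,4S,6Z,10Z,11aS)-10-bromo-3,6-dimethyl-2-oxo-2,3,3a,4,5,8,9,11a-octahydrocyclodeca[b]furan-4-yl (2E)-4-[(tert-butyldimethylsilyl)oxy]-2-methylbut-2-enoate | C/C1=C/CC/C(Br)=C/[C@H]2OC(=O)[C@@H](C)[C@@H]2[C@@H](OC(=O)/C(C)=C/CO[Si](C)(C)C(C)(C)C)C1 | intermediate
28 | (3S,3aR,4S,6Z,10Z,11aR)-10-(hydroxymethyl)-3,6-dimethyl-2-oxo-2,3,3a,4,5,8,9,11a-octahydrocyclodeca[b]furan-4-yl (2E)-4-[(tert-butyldimethylsilyl)oxy]-2-methylbut-2-enoate | C/C1=C/CC/C(CO)=C/[C@H]2OC(=O)[C@@H](C)[C@@H]2[C@@H](OC(=O)/C(C)=C/CO[Si](C)(C)C(C)(C)C)C1 | intermediate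
29 | (3S,3aR,4S,6Z,10Z,11aR)-10-(hydroxymethyl)-3,6-dimethyl-2-oxo-2,3,3a,4,5,8,9,11a-octahydrocyclodeca[b]furan-4-yl (2E)-4-hydroxy-2-methylbut-2-enoate | C/C1=C/CC/C(CO)=C/[C@H]2OC(=O)[C@@H](C)[C@@H]2[C@@H](OC(=O)/C(C)=C/CO)C1 | target

Total step count: 18 steps.
Longest linear sequence: 15 steps (steps 1–4, then 8–18).

Steps most likely to fail

1. Step 16 (ring closure). Transmetalation across the forming ten-membered ring may be slow, so that protodezincation, β-hydride elimination from the alkylpalladium species, intermolecular coupling to dimers and loss of site selectivity between the two bromines take over. The fallback changes the organometallic partner and the way it is made. Setting out from iodide 25, dehydroiodination (DBU, toluene, 80 °C) should give the conjugated (1S,3Z)-3-methylhexa-3,5-dien-1-yl ester F1. 9-BBN (THF, 0 to 25 °C) should hydroborate only its terminal vinyl group to the B-alkyl-9-borabicyclo[3.3.1]nonane F2, which is not isolated. A B-alkyl Suzuki–Miyaura macrocyclisation at the trans bromine (Pd(dppf)Cl2, AsPh3, Cs2CO3, THF/DMF/H2O, 45 °C, slow addition) comes back to the route at bromide 27.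

2. Step 17 (hydroxymethylation). Transfer of the sp3 hydroxymethyl group from tin to the hindered ring alkenylpalladium species may be slow, which would allow protodebromination and ionisation of the allylic C6–O lactone bond by zerovalent palladium at 80 °C. The fallback uses carbon monoxide as the one-carbon source. From bromide 27, palladium-catalysed reductive carbonylation (CO 1 atm, Bu3SnH added slowly, Pd(PPh3)4, THF, 50 °C) should give the (6Z,10Z)-10-formyl macrocyclic enal F3 with C15 at the aldehyde level. Luche reduction (NaBH4, CeCl3·7H2O, MeOH, −40 °C), which spares the lactone and the enoate, returns to alcohol 28.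

3. Step 14 (C8 carbinol). Facial selectivity may be poor if the inherent bias of the C7 stereocentre opposes the (R)-oxazaborolidine, and the β,γ-alkene of ketone 22 may migrate into conjugation before reduction. The fallback reduces to the other face and inverts during acylation. From ketone 22, reduction with the enantiomeric (S)-2-methyl-CBS-oxazaborolidine and catecholborane (toluene, −78 °C) should give the (8R)-alcohol, (3S,4R,5S)-5-(2,2-dibromoethenyl)-4-[(1R,3Z)-1-hydroxy-6-iodo-3-methylhex-3-en-1-yl]-3-methyloxolan-2-one F4. Mitsunobu esterification with acid 12 (PPh3, DIAD, toluene, 0 °C) should invert C8 and come back to the route at ester 25, so that step 15 is skipped.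

Further compounds
F1 | step 16 | (1S,3Z)-1-[(2S,3R,4S)-2-(2,2-dibromoethenyl)-4-methyl-5-oxooxolan-3-yl]-3-methylhexa-3,5-dien-1-yl (2E)-4-[(tert-butyldimethylsilyl)oxy]-2-methylbut-2-enoate | BrC(Br)=C[C@H]1OC(=O)[C@@H](C)[C@@H]1[C@@H](OC(=O)/C(C)=C/CO[Si](C)(C)C(C)(C)C)C/C(C)=C\C=C
F2 | step 16 | (1S,3Z)-6-(9-borabicyclo[3.3.1]nonan-9-yl)-1-[(2S,3R,4S)-2-(2,2-dibromoethenyl)-4-methyl-5-oxooxolan-3-yl]-3-methylhex-3-en-1-yl (2E)-4-[(tert-butyldimethylsilyl)oxy]-2-methylbut-2-enoate | BrC(Br)=C[C@H]1OC(=O)[C@@H](C)[C@@H]1[C@@H](OC(=O)/C(C)=C/CO[Si](C)(C)C(C)(C)C)C/C(C)=C\CCB1C2CCCC1CCC2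
F3 | step 17 | (3S,3aR,4S,6Z,10Z,11aR)-10-formyl-3,6-dimethyl-2-oxo-2,3,3a,4,5,8,9,11a-octahydrocyclodeca[b]furan-4-yl (2E)-4-[(tert-butyldimethylsilyl)oxy]-2-methylbut-2-enoate | C/C1=C/CC/C(C=O)=C/[C@H]2OC(=O)[C@@H](C)[C@@H]2[C@@H](OC(=O)/C(C)=C/CO[Si](C)(C)C(C)(C)C)C1
F4 | step 14 | (3S,4R,5S)-5-(2,2-dibromoethenyl)-4-[(1R,3Z)-1-hydroxy-6-iodo-3-methylhex-3-en-1-yl]-3-methyloxolan-2-one | BrC(Br)=C[C@H]1OC(=O)[C@@H](C)[C@@H]1[C@H](O)C/C(C)=C\CCI
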